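The vessel is closed, stirred and isothermal. In it, starting complex takes up incoming ligand and becomes complex with one exchanged, then complex with two exchanged, while side product appears beside them.

| flask | starting complex | incoming ligand | leaving ligand | remark | time |
|---|---|---|---|---|---|
| Tuesday's | 0.10 M | 0.13 M | 0.10 M | run made earlier |  |
| Monday's | 0.10 M | 0.35 M | 0.10 M | run made earlier |  |
| ash | 0.10 M | 0.150 M | 0.100 M |  | 3.0 min |
| maple | 0.10 M | 0.450 M | 0.100 M |  | 3.0 min |

| run | time / s | side product / % | starting complex / % | complex with two exchanged / % | complex with one exchanged / % |
|---|---|---|---|---|---|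
| Tuesday's | 20.0 | 0.3 | 69.0 | 2.2 | 30.4 |
| Tuesday's | 40.0 | 2.0 | 55.1 | 2.9 | 40.2 |
| Tuesday's | 50.0 | 3.2 | 51.0 | 3.7 | 42.0 |
| Tuesday's | 80.0 | 5.8 | 41.7 | 6.6 | 46.3 |
| Tuesday's | 90.0 | 6.9 | 39.9 | 5.8 | 47.2 |
| Tuesday's | 120 | 9.5 | 33.8 | 8.1 | 48.9 |
| Monday's | 10.0 | 1.2 | 55.1 | 3.8 | 40.2 |
| Monday's | 15.0 | 1.4 | 44.2 | 7.7 | 48.2 |
| Monday's | 25.0 | 2.2 | 32.8 | 11.4 | 52.7 |
| Monday's | 40.0 | 4.7 | 23.4 | 16.8 | 53.6 |
| Monday's | 50.0 | 6.4 | 20.2 | 19.1 | 54.2 |
| Monday's | 80.0 | 10.9 | 12.9 | 25.0 | 49.8 |
| Monday's | 120 | 16.5 | 8.6 | 32.7 | 43.5 |

(readings scatter by 0.5 percentage points)

- a species is counted by the starting complex in it: one side product counts as two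

- which of these there is most of at the end, counted by the starting complex in it, ash (starting complex / side product / complex with one exchanged / complex with two exchanged)
- which of these there is most of at the end, counted by the starting complex in it, maple (starting complex / side product / complex with one exchanged / complex with two exchanged)
- amount of the one of these that there is most of at the end, in percent of the starting complex charged, ash
- amount of the one of these that there is most of at the end, in percent of the starting complex charged, maple

My bench rule is pseudo-first-order. With starting complex and leaving ligand charged as in Monday's run, and if incoming ligand stays near its charge c_X, I take a flask read at time t to have gone as far as Monday's run at the Monday-equivalent time τ = t·c_X/0.35 M. In Monday's readings, complex with one exchanged leads complex with two exchanged by 25 percentage points at 80.0 s and by 11 points at 120 s. Carried straight on, these scattered readings put the close of that lead at τ× = 151 s, the crossing time, where the lead changes hands.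

The rule has a border. Tuesday's last reading sits at τ = 44.6 s, yet its complex with two exchanged reads 8.1%, about half of Monday's 16.8% at 40.0 s. The ratio I hold against this is the supply S = c_X/(2c_M), with c_M the charge of starting complex: the incoming ligand charged over what two exchanges of that charge take. It is 0.650 for Tuesday's run and 1.75 for Monday's.

Ash has S = 0.750, below 1, and τ = 77.1 s, short of the crossing. Tuesday's run, also below 1, lagged its τ, so I take the τ of ash as too long if anything, and I expect complex with one exchanged to lead in ash, near Monday's 49.8% at 80.0 s. Maple has S = 2.25 and τ = 231 s, past the crossing. Monday's last climb, carried on, puts complex with two exchanged in maple at 54.2%.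

The forecast names the same leaders, complex with one exchanged at 49% for ash and complex with two exchanged at 50% for maple, so it sits below me on maple. Its ground for ash is “ligand runs low, so the once-exchanged complex plateaus near 49%”.

Ash, short of the crossing, ends with complex with one exchanged at 49.5%, and maple, past it, ends with complex with two exchanged at 51.8%, so the forecast stands on both flasks, and my maple figure lies 2.4 points above the flask.

starting complex + incoming ligand ⇌ leaving ligand + complex with one exchanged (K = 1.31, k = 0.208 /M/s); complex with one exchanged + incoming ligand ⇌ leaving ligand + complex with two exchanged (K = 0.220, k = 0.0631 /M/s); starting complex + complex with two exchanged → side product (k = 0.199 /M/s); leaving ligand → by-product carried off (k = 0.0171 /s) At 0.879 min, maple makes complex with two exchanged 4.57 times faster than it uses it, each step taken net. At 3.00 min, maple makes complex with one exchanged at 0.0569 of the rate it uses it up, each step taken net. A neighbour of maple charged with 0.18 M of incoming ligand has τ = 92.6 s, short of the crossing, and at 3.00 min holds complex with one exchanged at 48.3%, against 18.1% of complex with two exchanged.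

The data are calculated for an exercise.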